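The data come from a simulation with made-up constants; noise was put on by code.

Read the delay in the teal run first, and keep it in view through the repeat.

| flask | starting material | reagent | precatalyst | remark | time |
|---|---|---|---|---|---|
| teal | 0.16 M | 1.1 equiv | 0.05 mol% | run made earlier |  |
| amber | 0.16 M | 1.5 equiv | 0.05 mol% | run made earlier |  |
| ochre | 0.16 M | 2.4 equiv | 0.05 mol% | run made earlier |  |
| gamma | 0.16 M | 1.10 equiv (fed, over 9.60 min) | 0.05 mol% | a stirred flask in which reagent is dosed at a steady rate over 9.60 min without added volume, worked up at 12 min | 12 min |
| zeta | 0.16 M | 1.10 equiv | 0.05 mol% | a single well-mixed tank run continuously and read at steady state, 60.0 min in it on average |  |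
| theta | 0.16 M | 1.10 equiv | 0.05 mol% | a single well-mixed tank run continuously and read at steady state, 12 min in it on average |  |
| delta | 0.16 M | 1.10 equiv | 0.05 mol% | a closed flask charged with all of it at once and left for 12 min | 12 min |

- teal (time / min: target / %, starting material / %): 2.00: 1.1, 99.0; 4.00: 2.9, 97.0; 5.00: 4.6, 94.6; 8.00: 10.6, 89.4
- amber (time / min: target / %, starting material / %): 0.833: 0.4, 99.5; 2.00: 1.1, 99.2; 4.00: 3.7, 96.4; 10.0: 17.3, 82.9
- ochre (time / min: target / %, starting material / %): 1.33: 0.6, 99.7; 3.00: 2.1, 97.4; 6.00: 8.7, 91.3; 10.0: 19.2, 80.3

(standard deviation of a reading: 0.3 percentage points)

- the stated concentrations are those of everything mixed, before any reaction; amounts are the same in each set-up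
- what was read earlier has a scatter of 0.3 percentage points, one standard deviation
- the feed brings no volume worth counting
- the earlier runs were made in a closed, stirred flask
- a reading or a percentage of target counts all its forms, free or not

- the set-up with the highest amount of target at the outlet or at the end, in percent of the starting material put in ("none" if the first two lie within 2 percentage points) (gamma / zeta / theta / delta / none)
- amount of target at the outlet or at the end, in percent of the starting material put in, gamma
- amount of target at the outlet or at the end, in percent of the starting material put in, zeta
- amount of target at the outlet or at the end, in percent of the starting material put in, theta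
- amount of target at the outlet or at the end, in percent of the starting material put in, delta

In the teal run, target gathers at 0.00550 min⁻¹ of the charge over the first reading, but at a faster 0.0200 min⁻¹ between the last two readings. Carried back, that late line meets zero target at 2.70 min. This intercept is the lag, the field's induction period.

The reckoning here, which is separate from the forecast, reaches delta by two ways. The teal line gives 18.6% at 12 min. The amber line, with slope 0.0227 min⁻¹, gives 21.8%. They part by 3.2 percentage points, and the amber figure is the one to distrust: that run carries 1.5 equiv against delta's 1.10 equiv, and its slope, read from 4.00 min to 10.0 min, is steeper. The teal figure stands.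

A tank needs one further question: does the rate follow target or the age of the liquid? Across the last two ochre readings, mean target is twice that across the last two teal readings, yet the slope is 0.0263 min⁻¹, 1.31 times the teal slope, with more reagent. So age is taken as the clock here.

In a well-mixed tank, a share exp(−lag/residence time) of the liquid is past the lag, and that share has on average one residence time of further reaction. Theta therefore comes to 19.2%, close to the figure for delta. The same expression gives zeta 115%, above the whole charge, so the line cannot hold there. That figure is kept as a ranking, zeta above theta. Gamma, fed rather than charged, receives no figure here.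

The forecast chose zeta, with gamma 21%, zeta 80%, theta 50% and delta 24%. Its ground for the tanks was: "Back-mixed tanks hold target, so they start at a high rate." On theta, the two differ by 31 points.

Delta ends at 19.7%, theta at 19.1%, gamma at 17.4%, and zeta, the best, at 46.5%.

    precatalyst → free catalyst (k = 7.60 × 10⁻⁴ s⁻¹)
    free catalyst + target ⇌ idle complex (K = 32.0 M⁻¹, k = 0.0260 M⁻¹ s⁻¹)
    catalyst intermediate B → free catalyst + target (k = 660 s⁻¹)
    reagent + catalyst intermediate A ⇌ catalyst intermediate B (K = 1.90 M⁻¹, k = 35.0 M⁻¹ s⁻¹)
    starting material + free catalyst → catalyst intermediate A (k = 49.0 M⁻¹ s⁻¹)
    free catalyst → spent catalyst (k = 0.00220 s⁻¹)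

In delta at 12.0 min, precatalyst still holds 57.9% of the catalyst charged. Read with the teal slope, gamma's end gives a lag of 3.30 min, longer than the teal lag by 0.600 min. At 6.00 min, gamma held 59.1% of its reagent charge.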